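The runs stem from a simulated flask for an exercise.

Loading the flask with 10 mol% of initiator is a decision about chain length, and the bench rule for it is one chain per initiator, so at complete conversion the rule promises 10.0 units per chain.

| flask | free monomer | protic impurity | initiator | remark | time |
|---|---|---|---|---|---|
| red | 0.67 M | 0.30 M | 10 mol% | run made earlier |  |
| amber | 1.5 M | 0.30 M | 10 mol% | run made earlier |  |
| flask | 1.0 M | 0.300 M | 10 mol% |  | 25 min |

- red (time / min: monomer in chains / %, free monomer / %): 2.50: 16, 59; 4.00: 19, 52; 6.00: 23, 44; 8.00: 24, 38; 12.0: 31, 31; 20.0: 32, 19; 30.0: 41, 17
- amber (time / min: monomer in chains / %, free monomer / %): 4.00: 30, 53; 8.00: 44, 39; 12.0: 51, 30; 15.0: 56, 21; 20.0: 65, 17; 25.0: 68, 10; 30.0: 72, 7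

(scatter of a reading: 1.5 percentage points)

- the average divides the monomer in chains by the number of chains begun, living and dead together
- what was read earlier has a scatter of 1.5 percentage points, one standard deviation
- reactions considered so far: free monomer + initiator -> living end + monomer in chains; free monomer + living end -> monomer in chains + living end; protic impurity + free monomer -> quenched substrate
- the earlier runs do not show the number of chains; that part of a forecast is a guess

1. average number of monomer units in a chain (chains begun, living or dead) at 25 min
2. part of the free monomer that has reacted at 25 min

That rule stops working once the protic impurity is not small against the free monomer. The border is read from a ratio of charges: impurity over monomer, 0.300 in the flask, is the lost share, the fraction of the charge that goes to quenched substrate if each impurity removes one monomer, the impurity being the limiting reagent of that side reaction. The same ratio is 0.448 for red and 0.200 for amber, and the last readings leave 42.0% and 21.0% unaccounted for. Once the lost share has gone to quenched substrate, chain length at a conversion is that conversion less the lost share, over the loading, with a ceiling of 7.00, though the count of one chain per initiator is a guess. Taking the flask midway between red and amber, my own reckoning gives a conversion of 86.0% and a length of 5.60.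

The forecast says 6 and 85%, holding that “the impurity consumes roughly its own molarity of monomer”.

The flask gives 5.38 and 83.7%.

    free monomer + initiator → living end + monomer in chains (k = 7.70 /M/min)
    free monomer + living end → monomer in chains + living end, rate k2*[living end]*[free monomer] (k = 0.500 /M/min)
    protic impurity + free monomer → quenched substrate (k = 0.690 /M/min)

The flask has not come to rest at 25 min: free monomer stands at 16.3%, while quenched substrate is already 29.9%, the lost share. Ten times the time leaves quenched substrate at 30.0%, lifts monomer in chains from 53.8% to 70.0%, takes the conversion to >99.9%, and brings the length to 7.00, against the ceiling of 7.00. The conversion moves 4 points at 8.5 mol% or 12 mol% of initiator.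

In the neighbouring flask with 4 mol% of initiator, the lost share stays 0.300 and the ceiling becomes 17.5. That neighbouring flask, computed, reaches a length of 7.63 at 60.5% conversion at 25 min, with 39% of its free monomer still there.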